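The flask takes 0.050 M of substrate, dosed evenly over 8.0 min, against 0.0500 M of solid reagent, none of it in solution at the start.

| setting | dawn | flask |
|---|---|---|
| substrate | 0.050 M (fed, over 8.0 min) | 0.050 M (fed, over 8.0 min) |
| solid reagent | 0.050 M | 0.0500 M |
| remark | the very flask that is asked about, followed so far |  |
| time |  | 8.0 min |

dawn run (percent of the substrate charged)

| time / min | target / % | substrate / % |
|---|---|---|
| 0.200 | 0 | 2 |
| 0.333 | 2 | 3 |
| 0.417 | 0 | 7 |
| 0.667 | 0 | 9 |
| 1.00 | 2 | 14 |
| 1.50 | 0 | 19 |
| 2.50 | 0 | 32 |

(each reading ± 1.5 percentage points)

- solid, in amounts per volume of the solution: solid reagent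
- at the start none of the solid reagent is in solution
- percentages count the whole charge, also what has not yet gone in

- concentration of target at 8.0 min, in M
- concentration of substrate at 8.0 min, in M

A substrate molecule that has entered the flask stands at one fork: it is still free, or it has reacted. The second branch can be counted from the feed rate, the whole charge divided by the dosing time, 0.00625 M min⁻¹: reacted substrate is the feed rate times the elapsed time, less [substrate].

In the first instants of the dawn run, at 0.200 min, the feed has delivered 2.50% of the charge and the reading is 2%. Later in the dawn run, at 2.50 min, the feed has delivered 31.2% and the reading is 32%. That difference of 0.75 percentage points is inside the scatter of 1.5 points, and target reads 0%. So far the dawn run reads, within its scatter, as plain accumulation of the feed, and its readings give no rate. At the end of dosing the feed has delivered 0.0500 M. The reckoning here commits to [substrate] just under that figure, with target somewhere inside the gap.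

The forecast reasons that “The reagent must dissolve first, so the rate likely grows as substrate times dissolved reagent”, and it gives 0.045 M substrate and 0.005 M target. Those two sum to the charge, so in the forecast the gap is target; the reckoning here names no figure for target, and differs there.

The flask gives 0.0470 M substrate and 6.63 × 10⁻⁴ M target at 8.0 min, which puts the forecast's target 7.54 times too high.

    substrate + target → side product (k = 0.270 M⁻¹ s⁻¹)
    substrate + partner → target, rate k2*[substrate]^1.5*[partner] (k = 0.270 M⁻¹·⁵ s⁻¹)
    2 substrate → homo dimer (k = 1.00 × 10⁻⁴ M⁻¹ s⁻¹)
    solid reagent ⇌ partner, rate k4*(cs4 - [partner]) while solid is left; crystals form when [partner] > cs4 (solubility = 8.70 mM, k = 0.00180 s⁻¹)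

The feed rate times 8.0 min, less [substrate], leaves 0.00296 M reacted, of which target holds 22.4%. The half-life of target by the step substrate + target into side product alone, with the whole charge counted as present at once, is 0.86 min, short against 8.0 min. In the neighbour flask with 0.085 M of substrate the feed rate is 0.0106 M min⁻¹, reacted substrate comes to 0.00584 M, and target holds 7.01 × 10⁻⁴ M of it, which is 12.0%.

The readings stem from a simulated flask with made-up constants, noise included.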